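**Retrosynthetic overview**
1. Ring C of the flavanone is closed last by a catalyst-controlled oxa-Michael addition (C2–O1) of a 2'-hydroxychalcone; the chalcone comes from a late Claisen–Schmidt union of acetophenone 14 (ring A) with dihydrobenzofuran aldehyde 33.
2. The dihydrofuran ring of 33 is made by an enantioselective rhodium-carbene C–H insertion of a diaryldiazomethane into a benzylic ether (C2–C3 bond), then C2 epimerisation to trans; the diaryl ketone comes from aldehyde 25 and arylboronate 3, the ether from a Mitsunobu reaction.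
3. Ring A (14) is built by three successive directed ortho-metalations (prenyl, prenyl, acetyl) of 1,3,5-tris(methoxymethoxy)benzene, itself obtained by oxidation of boronate 3.
4. All four benzene rings derive from resorcinol and 4-bromophenol; boronate 3 feeds both halves.
5. Ring order: dihydrofuran ring (step 18), then pyranone ring C (step 22), then global MOM removal.

Assumption: the sense of induction of Rh2(R-PTAD)4 (step 18) is assigned by analogy with model systems; if the opposite sense is found, the mirror-image catalyst (Rh2(S-PTAD)4) is used with no other change. Step 22 is written for the thiourea pseudo-enantiomer that gives the configuration drawn.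

**Step 1**
Reactants: 1 resorcinol
Product: 2 1,3-bis(methoxymethoxy)benzene
Conditions: MOMCl (2.4 equiv), NaH (2.4 equiv), DMF, 0 °C → rt
Reagents that add atoms: chloromethyl methyl ether (COCCl)
Why: Williamson-type O-alkylation of both phenoxides installs base-stable MOM acetals that survive borylation and organolithium chemistry and come off with dilute acid at the end.

**Step 2**
Reactants: 2 1,3-bis(methoxymethoxy)benzene
Product: 3 2-[3,5-bis(methoxymethoxy)phenyl]-4,4,5,5-tetramethyl-1,3,2-dioxaborolane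
Conditions: B2pin2 (1.0 equiv), [Ir(OMe)(cod)]2 (1.5 mol %), dtbpy (3 mol %), THF, 80 °C
Reagents that add atoms: bis(pinacolato)diboron (CC1(C)OB(OC1(C)C)B1OC(C)(C)C(C)(C)O1)
Why: Sterically governed iridium-catalysed aromatic C–H borylation (Hartwig–Miyaura type) takes place only at C5, the single ring C–H with no ortho substituent.

**Step 3**
Reactants: 3 2-[3,5-bis(methoxymethoxy)phenyl]-4,4,5,5-tetramethyl-1,3,2-dioxaborolane
Product: 4 3,5-bis(methoxymethoxy)phenol
Conditions: H2O2 (30 % aq), NaOH (1 equiv), THF/H2O, 0 °C → rt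
Reagents that add atoms: hydrogen peroxide (OO)
Why: Oxidative C–B to C–O conversion (1,2-aryl shift of the boron peroxo ate complex) proceeds under basic conditions that leave the MOM ethers intact.

**Step 4**
Reactants: 4 3,5-bis(methoxymethoxy)phenol
Product: 5 1,3,5-tris(methoxymethoxy)benzene
Conditions: MOMCl (1.2 equiv), NaH (1.2 equiv), DMF, 0 °C → rt
Reagents that add atoms: chloromethyl methyl ether (COCCl)
Why: MOM protection of the phenoxide gives a threefold-symmetric arene in which every ring C–H lies between two ortho-directing OMOM groups.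

**Step 5**
Reactants: 5 1,3,5-tris(methoxymethoxy)benzene; 6 prenyl bromide (1-bromo-3-methylbut-2-ene)
Product: 8 1,3,5-tris(methoxymethoxy)-2-(3-methylbut-2-en-1-yl)benzene, via aryllithium 7 (not isolated)
Conditions: n-BuLi (1.1 equiv), THF, 0 °C; then CuBr·SMe2 (10 mol %), prenyl bromide, −78 °C → rt
Reagents that add atoms: none
Why: Directed ortho-metalation between two OMOM groups followed by copper-catalysed SN2 allylation of the aryllithium gives the linear prenyl arene.

**Step 6**
Reactants: 8 1,3,5-tris(methoxymethoxy)-2-(3-methylbut-2-en-1-yl)benzene; 6 prenyl bromide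
Product: 10 1,3,5-tris(methoxymethoxy)-2,4-bis(3-methylbut-2-en-1-yl)benzene, via aryllithium 9 (not isolated)
Conditions: n-BuLi, TMEDA, THF, −20 → 0 °C; then CuBr·SMe2 (10 mol %), prenyl bromide, −78 °C → rt
Reagents that add atoms: none
Why: A second directed ortho-metalation at either of the two equivalent remaining ring positions (each still flanked by two OMOM groups) is kinetically faster than lateral deprotonation of the prenyl CH2, and the aryllithium is allylated as before.

**Step 7**
Reactants: 10 1,3,5-tris(methoxymethoxy)-2,4-bis(3-methylbut-2-en-1-yl)benzene; 11 N-methoxy-N-methylacetamide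
Product: 13 1-[2,4,6-tris(methoxymethoxy)-3,5-bis(3-methylbut-2-en-1-yl)phenyl]ethan-1-one, via aryllithium 12 (not isolated)
Conditions: n-BuLi, TMEDA, THF, −20 → 0 °C; then MeC(O)N(OMe)Me, −78 → 0 °C; H2O
Reagents that add atoms: none
Why: Directed ortho-metalation at the last ring C–H and Weinreb ketone synthesis, in which the chelated tetrahedral adduct prevents over-addition and releases the methyl ketone only on quench.

**Step 8**
Reactants: 13 1-[2,4,6-tris(methoxymethoxy)-3,5-bis(3-methylbut-2-en-1-yl)phenyl]ethan-1-one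
Product: 14 1-[2-hydroxy-4,6-bis(methoxymethoxy)-3,5-bis(3-methylbut-2-en-1-yl)phenyl]ethan-1-one
Conditions: MgBr2·OEt2 (1.5 equiv), Et2O/CH2Cl2, 0 °C → rt; H2O work-up
Reagents that add atoms: none
Why: Chelation-controlled Lewis-acid acetal cleavage: magnesium bridges the carbonyl and one ortho OMOM, so only that acetal is cut, and the resulting magnesium phenolate ties up the carbonyl and shields the second ortho OMOM, while the para OMOM cannot chelate.

**Step 9**
Reactants: 1 resorcinol; 15 N,N-dimethylformamide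
Product: 17 2,4-dihydroxybenzaldehyde, via Vilsmeier iminium chloride 16 (not isolated)
Conditions: POCl3, MeCN, −15 °C → rt; then H2O, 50 °C
Reagents that add atoms: water (O)
Why: Vilsmeier–Haack formylation attacks the position para to one hydroxyl and ortho to the other, and hydrolysis of the iminium salt gives the aldehyde.

**Step 10**
Reactants: 17 2,4-dihydroxybenzaldehyde
Product: 18 5-bromo-2,4-dihydroxybenzaldehyde
Conditions: Br2 (1.0 equiv), AcOH, rt
Reagents that add atoms: bromine (BrBr)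
Why: Electrophilic aromatic bromination goes to C5 (ortho to the 4-OH, para to the 2-OH), which is less hindered than C3 between the two oxygens.

**Step 11**
Reactants: 18 5-bromo-2,4-dihydroxybenzaldehyde
Product: 19 5-bromo-2-hydroxy-4-(methoxymethoxy)benzaldehyde
Conditions: MOMCl (1.05 equiv), K2CO3, acetone, 0 °C → rt
Reagents that add atoms: chloromethyl methyl ether (COCCl)
Why: Selective O-alkylation: the 2-OH is locked in a hydrogen bond to the aldehyde, so the more acidic, free 4-OH is protected.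

**Step 12**
Reactants: 20 4-bromophenol
Product: 21 1-bromo-4-(methoxymethoxy)benzene
Conditions: MOMCl (1.2 equiv), NaH (1.2 equiv), DMF, 0 °C → rt
Reagents that add atoms: chloromethyl methyl ether (COCCl)
Why: Williamson-type MOM protection of the phenoxide makes the ring compatible with organolithium chemistry.

**Step 13**
Reactants: 21 1-bromo-4-(methoxymethoxy)benzene; 15 N,N-dimethylformamide
Product: 24 [4-(methoxymethoxy)phenyl]methanol, via aryllithium 22 (not isolated), via 4-(methoxymethoxy)benzaldehyde 23 (not isolated)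
Conditions: n-BuLi, THF, −78 °C; DMF, −78 → 0 °C; then MeOH, NaBH4, 0 °C
Reagents that add atoms: none
Why: Bromine–lithium exchange, Bouveault formylation and in-situ borohydride reduction give the benzylic alcohol in one pot.

**Step 14**
Reactants: 19 5-bromo-2-hydroxy-4-(methoxymethoxy)benzaldehyde; 24 [4-(methoxymethoxy)phenyl]methanol
Product: 25 5-bromo-4-(methoxymethoxy)-2-{[4-(methoxymethoxy)phenyl]methoxy}benzaldehyde
Conditions: PPh3, DIAD, THF, 0 °C → rt
Reagents that add atoms: none
Why: Mitsunobu etherification of the acidic salicylaldehyde phenol with a primary benzylic alcohol avoids handling an unstable electron-rich benzyl halide.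

**Step 15**
Reactants: 25 5-bromo-4-(methoxymethoxy)-2-{[4-(methoxymethoxy)phenyl]methoxy}benzaldehyde; 3 2-[3,5-bis(methoxymethoxy)phenyl]-4,4,5,5-tetramethyl-1,3,2-dioxaborolane
Product: 26 [3,5-bis(methoxymethoxy)phenyl](5-bromo-4-(methoxymethoxy)-2-{[4-(methoxymethoxy)phenyl]methoxy}phenyl)methanol (racemic)
Conditions: [Rh(OH)(cod)]2 (3 mol %), P(t-Bu)3 (6 mol %), KOH (aq, 2 equiv), dioxane, 60 °C
Reagents that add atoms: none
Why: Rhodium-catalysed 1,2-addition of the arylboron reagent to the aldehyde (Miyaura-type) tolerates the aryl bromide and the MOM ethers, and the racemic carbinol centre it creates is removed in the next step.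

**Step 16**
Reactants: 26 the racemic diarylmethanol
Product: 27 [3,5-bis(methoxymethoxy)phenyl](5-bromo-4-(methoxymethoxy)-2-{[4-(methoxymethoxy)phenyl]methoxy}phenyl)methanone
Conditions: MnO2 (activated, excess), CH2Cl2, rt
Reagents that add atoms: none
Why: Mild heterogeneous oxidation of a doubly benzylic alcohol to the benzophenone leaves acetals and the aryl bromide untouched.

**Step 17**
Reactants: 27 the diaryl ketone
Product: 28 {[3,5-bis(methoxymethoxy)phenyl](5-bromo-4-(methoxymethoxy)-2-{[4-(methoxymethoxy)phenyl]methoxy}phenyl)methylidene}hydrazine (E/Z mixture)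
Conditions: N2H4·H2O (10 equiv), AcOH (cat.), EtOH, 80 °C
Reagents that add atoms: hydrazine (NN)
Why: Condensation of the ketone with excess hydrazine gives the N-unsubstituted hydrazone, the excess suppressing azine formation.

**Step 18**
Reactants: 28 the hydrazone
Product: 30 (2S,3R)-5-bromo-3-[3,5-bis(methoxymethoxy)phenyl]-6-(methoxymethoxy)-2-[4-(methoxymethoxy)phenyl]-2,3-dihydro-1-benzofuran (2,3-cis), via diaryldiazomethane 29 (not isolated)
Conditions: MnO2, CH2Cl2, 0 °C, filter; then Rh2(R-PTAD)4 (1 mol %), CH2Cl2, −20 °C → rt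
Reagents that add atoms: none
Why: Dehydrogenation to the diaryldiazomethane and intramolecular 1,5 C–H insertion of the donor/donor rhodium carbene into the benzylic ether C–H closes the dihydrofuran ring; the chiral carboxylate ligands select the carbene face and set C3 as R, and the concerted insertion gives the 2,3-cis relationship (C2 S).

**Step 19**
Reactants: 30 the cis-dihydrobenzofuran
Product: 31 (2R,3R)-5-bromo-3-[3,5-bis(methoxymethoxy)phenyl]-6-(methoxymethoxy)-2-[4-(methoxymethoxy)phenyl]-2,3-dihydro-1-benzofuran (2,3-trans)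
Conditions: TFA (2 equiv), CH2Cl2, −20 → 0 °C; Et3N quench
Reagents that add atoms: none
Why: Acid-mediated epimerisation: reversible heterolysis of the C2–O bond to the para-alkoxybenzylic cation and ring re-closure gives the thermodynamically preferred trans isomer, inverting C2 to R while C3 (R) is untouched.

**Step 20**
Reactants: 31 the trans-dihydrobenzofuran bromide; 15 N,N-dimethylformamide
Product: 33 (2R,3R)-3-[3,5-bis(methoxymethoxy)phenyl]-6-(methoxymethoxy)-2-[4-(methoxymethoxy)phenyl]-2,3-dihydro-1-benzofuran-5-carbaldehyde, via aryllithium 32 (not isolated)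
Conditions: n-BuLi, THF, −78 °C; DMF; H2O
Reagents that add atoms: none
Why: Bromine–lithium exchange at −78 °C is faster than any deprotonation at C3 or ortho-metalation, and Bouveault formylation of the aryllithium gives the aldehyde without touching the stereocentres.

**Step 21**
Reactants: 14 1-[2-hydroxy-4,6-bis(methoxymethoxy)-3,5-bis(3-methylbut-2-en-1-yl)phenyl]ethan-1-one; 33 the dihydrobenzofuran aldehyde
Product: 34 (2E)-1-[2-hydroxy-4,6-bis(methoxymethoxy)-3,5-bis(3-methylbut-2-en-1-yl)phenyl]-3-[(2R,3R)-3-[3,5-bis(methoxymethoxy)phenyl]-6-(methoxymethoxy)-2-[4-(methoxymethoxy)phenyl]-2,3-dihydro-1-benzofuran-5-yl]prop-2-en-1-one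
Conditions: KOH (excess), EtOH/THF/H2O, rt, 24–48 h
Reagents that add atoms: none
Why: Claisen–Schmidt aldol condensation joins the two halves; E1cB dehydration gives the E-enone, and all protecting groups and both stereocentres are base-stable.

**Step 22**
Reactants: 34 the 2'-hydroxychalcone
Product: 35 (2S)-2-[(2R,3R)-3-[3,5-bis(methoxymethoxy)phenyl]-6-(methoxymethoxy)-2-[4-(methoxymethoxy)phenyl]-2,3-dihydro-1-benzofuran-5-yl]-5,7-bis(methoxymethoxy)-6,8-bis(3-methylbut-2-en-1-yl)-2,3-dihydro-4H-chromen-4-one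
Conditions: quinidine- or quinine-derived 9-epi-amino thiourea bearing a 3,5-bis(trifluoromethyl)phenyl group (10 mol %; the pseudo-enantiomer that leads to the 2S flavanone), toluene, 0 °C → rt
Reagents that add atoms: none
Why: Intramolecular oxa-Michael addition under bifunctional catalysis (the quinuclidine deprotonates the phenol, the thiourea hydrogen-bonds the enone) closes ring C on one enone face to set C2 as S; the minor C2 epimer is a diastereomer and is removed by chromatography.

**Step 23**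
Reactants: 35 the hexa-MOM flavanone
Product: 36 (2S)-2-[(2R,3R)-3-(3,5-dihydroxyphenyl)-6-hydroxy-2-(4-hydroxyphenyl)-2,3-dihydro-1-benzofuran-5-yl]-5,7-dihydroxy-6,8-bis(3-methylbut-2-en-1-yl)-2,3-dihydro-4H-chromen-4-one (CNP0230984.1)
Conditions: 3 M HCl (aq)/MeOH/THF, 40 °C
Reagents that add atoms: none
Why: Acid-catalysed acetal exchange removes all six MOM groups as dimethoxymethane under conditions mild enough to spare the prenyl groups and the flavanone C2, and the trans dihydrobenzofuran is already the thermodynamic isomer.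

**Compound list**
1 | resorcinol (benzene-1,3-diol) | Oc1cccc(O)c1 | starting material
2 | 1,3-bis(methoxymethoxy)benzene | COCOc1cccc(OCOC)c1 | intermediate
3 | 2-[3,5-bis(methoxymethoxy)phenyl]-4,4,5,5-tetramethyl-1,3,2-dioxaborolane | COCOc1cc(OCOC)cc(c1)B1OC(C)(C)C(C)(C)O1 | intermediate
4 | 3,5-bis(methoxymethoxy)phenol | COCOc1cc(O)cc(OCOC)c1 | intermediate
5 | 1,3,5-tris(methoxymethoxy)benzene | COCOc1cc(OCOC)cc(OCOC)c1 | intermediate
6 | prenyl bromide (1-bromo-3-methylbut-2-ene) | CC(C)=CCBr | starting material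
7 | [2,4,6-tris(methoxymethoxy)phenyl]lithium | [Li]c1c(OCOC)cc(OCOC)cc1OCOC | intermediate
8 | 1,3,5-tris(methoxymethoxy)-2-(3-methylbut-2-en-1-yl)benzene | CC(C)=CCc1c(OCOC)cc(OCOC)cc1OCOC | intermediate
9 | [2,4,6-tris(methoxymethoxy)-3-(3-methylbut-2-en-1-yl)phenyl]lithium | [Li]c1c(OCOC)cc(OCOC)c(CC=C(C)C)c1OCOC | intermediate
10 | 1,3,5-tris(methoxymethoxy)-2,4-bis(3-methylbut-2-en-1-yl)benzene | CC(C)=CCc1c(OCOC)cc(OCOC)c(CC=C(C)C)c1OCOC | intermediate
11 | N-methoxy-N-methylacetamide | CC(=O)N(C)OC | starting material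
12 | [2,4,6-tris(methoxymethoxy)-3,5-bis(3-methylbut-2-en-1-yl)phenyl]lithium | [Li]c1c(OCOC)c(CC=C(C)C)c(OCOC)c(CC=C(C)C)c1OCOC | intermediate
13 | 1-[2,4,6-tris(methoxymethoxy)-3,5-bis(3-methylbut-2-en-1-yl)phenyl]ethan-1-one | CC(=O)c1c(OCOC)c(CC=C(C)C)c(OCOC)c(CC=C(C)C)c1OCOC | intermediate
14 | 1-[2-hydroxy-4,6-bis(methoxymethoxy)-3,5-bis(3-methylbut-2-en-1-yl)phenyl]ethan-1-one | CC(=O)c1c(O)c(CC=C(C)C)c(OCOC)c(CC=C(C)C)c1OCOC | intermediate
15 | N,N-dimethylformamide | CN(C)C=O | starting material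
16 | N-[(2,4-dihydroxyphenyl)methylidene]-N-methylmethanaminium chloride | C[N+](C)=Cc1ccc(O)cc1O.[Cl-] | intermediate
17 | 2,4-dihydroxybenzaldehyde | O=Cc1ccc(O)cc1O | intermediate
18 | 5-bromo-2,4-dihydroxybenzaldehyde | O=Cc1cc(Br)c(O)cc1O | intermediate
19 | 5-bromo-2-hydroxy-4-(methoxymethoxy)benzaldehyde | O=Cc1cc(Br)c(OCOC)cc1O | intermediate
20 | 4-bromophenol | Oc1ccc(Br)cc1 | starting material
21 | 1-bromo-4-(methoxymethoxy)benzene | COCOc1ccc(Br)cc1 | intermediate
22 | [4-(methoxymethoxy)phenyl]lithium | [Li]c1ccc(OCOC)cc1 | intermediate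
23 | 4-(methoxymethoxy)benzaldehyde | O=Cc1ccc(OCOC)cc1 | intermediate
24 | [4-(methoxymethoxy)phenyl]methanol | OCc1ccc(OCOC)cc1 | intermediate
25 | 5-bromo-4-(methoxymethoxy)-2-{[4-(methoxymethoxy)phenyl]methoxy}benzaldehyde | O=Cc1cc(Br)c(OCOC)cc1OCc1ccc(OCOC)cc1 | intermediate
26 | [3,5-bis(methoxymethoxy)phenyl](5-bromo-4-(methoxymethoxy)-2-{[4-(methoxymethoxy)phenyl]methoxy}phenyl)methanol (racemic) | OC(c1cc(OCOC)cc(OCOC)c1)c1cc(Br)c(OCOC)cc1OCc1ccc(OCOC)cc1 | intermediate
27 | [3,5-bis(methoxymethoxy)phenyl](5-bromo-4-(methoxymethoxy)-2-{[4-(methoxymethoxy)phenyl]methoxy}phenyl)methanone | O=C(c1cc(OCOC)cc(OCOC)c1)c1cc(Br)c(OCOC)cc1OCc1ccc(OCOC)cc1 | intermediate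
28 | {[3,5-bis(methoxymethoxy)phenyl](5-bromo-4-(methoxymethoxy)-2-{[4-(methoxymethoxy)phenyl]methoxy}phenyl)methylidene}hydrazine (E/Z mixture) | NN=C(c1cc(OCOC)cc(OCOC)c1)c1cc(Br)c(OCOC)cc1OCc1ccc(OCOC)cc1 | intermediate
29 | 1-bromo-5-{diazo[3,5-bis(methoxymethoxy)phenyl]methyl}-2-(methoxymethoxy)-4-{[4-(methoxymethoxy)phenyl]methoxy}benzene | [N-]=[N+]=C(c1cc(OCOC)cc(OCOC)c1)c1cc(Br)c(OCOC)cc1OCc1ccc(OCOC)cc1 | intermediate
30 | (2S,3R)-5-bromo-3-[3,5-bis(methoxymethoxy)phenyl]-6-(methoxymethoxy)-2-[4-(methoxymethoxy)phenyl]-2,3-dihydro-1-benzofuran (cis) | Brc1cc2c(cc1OCOC)O[C@H](c1ccc(OCOC)cc1)[C@@H]2c1cc(OCOC)cc(OCOC)c1 | intermediate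
31 | (2R,3R)-5-bromo-3-[3,5-bis(methoxymethoxy)phenyl]-6-(methoxymethoxy)-2-[4-(methoxymethoxy)phenyl]-2,3-dihydro-1-benzofuran (trans) | Brc1cc2c(cc1OCOC)O[C@@H](c1ccc(OCOC)cc1)[C@@H]2c1cc(OCOC)cc(OCOC)c1 | intermediate
32 | [(2R,3R)-3-[3,5-bis(methoxymethoxy)phenyl]-6-(methoxymethoxy)-2-[4-(methoxymethoxy)phenyl]-2,3-dihydro-1-benzofuran-5-yl]lithium | [Li]c1cc2c(cc1OCOC)O[C@@H](c1ccc(OCOC)cc1)[C@@H]2c1cc(OCOC)cc(OCOC)c1 | intermediate
33 | (2R,3R)-3-[3,5-bis(methoxymethoxy)phenyl]-6-(methoxymethoxy)-2-[4-(methoxymethoxy)phenyl]-2,3-dihydro-1-benzofuran-5-carbaldehyde | O=Cc1cc2c(cc1OCOC)O[C@@H](c1ccc(OCOC)cc1)[C@@H]2c1cc(OCOC)cc(OCOC)c1 | intermediate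
34 | (2E)-1-[2-hydroxy-4,6-bis(methoxymethoxy)-3,5-bis(3-methylbut-2-en-1-yl)phenyl]-3-[(2R,3R)-3-[3,5-bis(methoxymethoxy)phenyl]-6-(methoxymethoxy)-2-[4-(methoxymethoxy)phenyl]-2,3-dihydro-1-benzofuran-5-yl]prop-2-en-1-one | CC(C)=CCc1c(OCOC)c(CC=C(C)C)c(O)c(C(=O)/C=C/c2cc3c(cc2OCOC)O[C@@H](c2ccc(OCOC)cc2)[C@@H]3c2cc(OCOC)cc(OCOC)c2)c1OCOC | intermediate
35 | (2S)-2-[(2R,3R)-3-[3,5-bis(methoxymethoxy)phenyl]-6-(methoxymethoxy)-2-[4-(methoxymethoxy)phenyl]-2,3-dihydro-1-benzofuran-5-yl]-5,7-bis(methoxymethoxy)-6,8-bis(3-methylbut-2-en-1-yl)-2,3-dihydro-4H-chromen-4-one | CC(C)=CCc1c(OCOC)c(CC=C(C)C)c2c(c1OCOC)C(=O)C[C@@H](c1cc3c(cc1OCOC)O[C@@H](c1ccc(OCOC)cc1)[C@@H]3c1cc(OCOC)cc(OCOC)c1)O2 | intermediate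
36 | (2S)-2-[(2R,3R)-3-(3,5-dihydroxyphenyl)-6-hydroxy-2-(4-hydroxyphenyl)-2,3-dihydro-1-benzofuran-5-yl]-5,7-dihydroxy-6,8-bis(3-methylbut-2-en-1-yl)-2,3-dihydro-4H-chromen-4-one | CC(C)=CCc1c(O)c(CC=C(C)C)c2c(c1O)C(=O)C[C@@H](c1cc3c(cc1O)O[C@@H](c1ccc(O)cc1)[C@@H]3c1cc(O)cc(O)c1)O2 | target

**Totals**
Total step count: 23.
Longest linear sequence: 13 steps (resorcinol through steps 9, 10, 11, 14, 15, 16, 17, 18, 19, 20, 21, 22, 23).

**Steps most likely to fail**

Step 22 (asymmetric oxa-Michael). A non-activated chalcone gives only a modest facial bias with hydrogen-bonding catalysts, so the 2S:2R ratio may be low. The fallback sets out from 31 and 14 and comes back at 35. Bromide 31 is lithiated as in step 20 (aryllithium 32), trapped with B(Oi-Pr)3 and hydrolysed to [(2R,3R)-3-[3,5-bis(methoxymethoxy)phenyl]-6-(methoxymethoxy)-2-[4-(methoxymethoxy)phenyl]-2,3-dihydro-1-benzofuran-5-yl]boronic acid F1. Acetophenone 14 is condensed with DMF dimethyl acetal (toluene, 90 °C) to (2E)-3-(dimethylamino)-1-[2-hydroxy-4,6-bis(methoxymethoxy)-3,5-bis(3-methylbut-2-en-1-yl)phenyl]prop-2-en-1-one F2, which cyclises with loss of dimethylamine (AcOH, 60 °C) to 5,7-bis(methoxymethoxy)-6,8-bis(3-methylbut-2-en-1-yl)-4H-chromen-4-one F3. F1 and F3 are then joined by a rhodium-catalysed asymmetric 1,4-addition ([RhCl(C2H4)2]2 with a chiral diene or an electron-poor atropisomeric bisphosphine, aqueous KOH, toluene, 40 °C). This forms the C2–aryl bond and the 2S centre in one catalyst-controlled step and gives 35 directly.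

Step 19 (C2 epimerisation with the MOM ethers kept). The window between ionisation of the benzylic C2–O bond and loss of aryl MOM groups may be too narrow. The fallback sets out from 30 and comes back at 31. Treatment of 30 with 3 M HCl in MeOH at 50 °C deliberately removes all four MOM groups and equilibrates C2 through the para-hydroxybenzylic cation, giving trans 5-[(2R,3R)-5-bromo-6-hydroxy-2-(4-hydroxyphenyl)-2,3-dihydro-1-benzofuran-3-yl]benzene-1,3-diol F4. Re-protection of the four phenols (MOMCl, NaH, DMF, 0 °C) returns 31.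

Step 8 (ortho-selective removal of one MOM group). The twisted carbonyl of the hexasubstituted acetophenone may chelate poorly, leading to para cleavage or double cleavage. The fallback sets out from 13 and comes back at 14. All three MOM groups are removed (HCl, MeOH, rt) to give 1-[2,4,6-trihydroxy-3,5-bis(3-methylbut-2-en-1-yl)phenyl]ethan-1-one F5. The selectivity is then obtained in the protection direction: MOMCl (2.2 equiv) and i-Pr2NEt in CH2Cl2 alkylate only the two hydroxyls that are not locked in the hydrogen bond to the carbonyl, giving 14.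

**Further compounds**
F1 | step 22 | [(2R,3R)-3-[3,5-bis(methoxymethoxy)phenyl]-6-(methoxymethoxy)-2-[4-(methoxymethoxy)phenyl]-2,3-dihydro-1-benzofuran-5-yl]boronic acid | OB(O)c1cc2c(cc1OCOC)O[C@@H](c1ccc(OCOC)cc1)[C@@H]2c1cc(OCOC)cc(OCOC)c1
F2 | step 22 | (2E)-3-(dimethylamino)-1-[2-hydroxy-4,6-bis(methoxymethoxy)-3,5-bis(3-methylbut-2-en-1-yl)phenyl]prop-2-en-1-one | CN(C)/C=C/C(=O)c1c(O)c(CC=C(C)C)c(OCOC)c(CC=C(C)C)c1OCOC
F3 | step 22 | 5,7-bis(methoxymethoxy)-6,8-bis(3-methylbut-2-en-1-yl)-4H-chromen-4-one | CC(C)=CCc1c(OCOC)c(CC=C(C)C)c2occc(=O)c2c1OCOC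
F4 | step 19 | 5-[(2R,3R)-5-bromo-6-hydroxy-2-(4-hydroxyphenyl)-2,3-dihydro-1-benzofuran-3-yl]benzene-1,3-diol | Brc1cc2c(cc1O)O[C@@H](c1ccc(O)cc1)[C@@H]2c1cc(O)cc(O)c1
F5 | step 8 | 1-[2,4,6-trihydroxy-3,5-bis(3-methylbut-2-en-1-yl)phenyl]ethan-1-one | CC(=O)c1c(O)c(CC=C(C)C)c(O)c(CC=C(C)C)c1O
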